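## Retrosynthetic overview

1. The plan rests on the cyclohexene ring C1–C6. Quaternary C1 (CH3 and alkene carbon Cb) sits next to C6(H)(coumarin B), which sits next to C5=C4(CH3), and C2H2–C3H2 ties C1 back to C4.
2. The Z alkene Ca=Cb comes from an alkyne by semi-hydrogenation. The alkyne comes from Sonogashira coupling of 8-iodo-5,7-dimethoxycoumarin (coumarin A) with a C1-ethynyl compound, which comes from the C1-carbaldehyde.
3. In that aldehyde, O=CH–C1–C6–C5=C4 is a γ,δ-unsaturated carbonyl unit. Undoing a [3,3] shift (open C1–C6, join the formyl O to C4) gives an (R)-2-styryl-2,5-dimethyl-3,4-dihydro-2H-pyran whose single ether stereocentre encodes both C1 and C6.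
4. The styryl group comes from a Heck coupling of the same iodide with (R)-2-vinyl-2,5-dimethyl-3,4-dihydro-2H-pyran, which is made from (R)-linalool.
5. Ring order: the pyran ring is made first and is then contracted to the carbocycle. Both coumarin ring systems are bought.

Key step: step 9

Assumption: natural (R)-(−)-linalool of high enantiomeric purity is used, since its carbinol carbon is the only source of chirality, and iodination of 5,7-dimethoxycoumarin is taken to occur at C8, the usual site in 5,7-dialkoxybenzopyranones.

## Route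

Step 1
Reactants: 1 (R)-(−)-linalool
Product: 4 (5R)-5-ethenyl-5-methyloxolan-2-ol (lactol; both anomers), via secondary ozonide 2 (not isolated), via hydroxy aldehyde 3 (not isolated)
Conditions: O3, CH2Cl2, Sudan Red 7B (end-point indicator), −78 °C; then Me2S, −78 °C → rt
Reagents that add atoms: ozone, [O-][O+]=O
Why: Criegee ozonolysis follows alkene nucleophilicity, so the trisubstituted C6=C7 bond should be consumed before the monosubstituted vinyl group when ozone uptake stops at the dye end-point; reductive work-up gives the γ-hydroxy aldehyde, which closes to the five-membered lactol without touching the carbinol stereocentre.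

Step 2
Reactants: 4 (5R)-5-ethenyl-5-methyloxolan-2-ol
Product: 5 (3R)-3-methylhept-1-ene-3,6-diol (both C6 epimers)
Conditions: MeMgBr (3 equiv), THF, 0 °C → rt; aq NH4Cl
Reagents that add atoms: methylmagnesium bromide, C[Mg]Br
Why: This is a Grignard addition to the open aldehyde tautomer of a lactol (the first equivalent deprotonates the OH); the new carbinol centre forms without control, which is harmless because step 3 removes it.

Step 3
Reactants: 5 (3R)-3-methylhept-1-ene-3,6-diol
Product: 6 (5R)-5-hydroxy-5-methylhept-6-en-2-one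
Conditions: Dess–Martin periodinane (1.2 equiv), CH2Cl2, 0 °C → rt
Reagents that add atoms: none
Why: Dess–Martin oxidation can act only on the secondary alcohol, because the tertiary allylic alcohol has no carbinol hydrogen and, unlike with oxochromium reagents, should not undergo oxidative allylic transposition.

Step 4
Reactants: 6 (5R)-5-hydroxy-5-methylhept-6-en-2-one
Product: 7 (3R)-7-methoxy-3,6-dimethylhepta-1,6-dien-3-ol (E/Z mixture at the enol ether)
Conditions: Ph3P+CH2OMe Cl− (3 equiv), KOtBu (3 equiv), THF, 0 °C; then 6, 0 °C → rt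
Reagents that add atoms: (methoxymethyl)triphenylphosphonium chloride, COC[P+](c1ccccc1)(c1ccccc1)c1ccccc1.[Cl-]
Why: Wittig methoxymethylenation of a methyl ketone is routine; excess ylide covers the free hydroxyl and draws the ketone out of its hemiketal form, and the enol ether geometry does not matter because both isomers converge in step 5.

Step 5
Reactants: 7 (3R)-7-methoxy-3,6-dimethylhepta-1,6-dien-3-ol
Product: 8 (6R)-6-ethenyl-2-methoxy-3,6-dimethyloxane (diastereomers at C2 and C3)
Conditions: PPTS (5 mol %), 4 Å MS, CH2Cl2, rt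
Reagents that add atoms: none
Why: Protonation of the enol ether and capture of the oxocarbenium ion by the tertiary hydroxyl (intramolecular acetalisation) closes the six-membered ring; the acid is too weak to ionise the tertiary allylic C–O bond, and the uncontrolled C2 and C3 centres vanish in step 6.

Step 6
Reactants: 8 (6R)-6-ethenyl-2-methoxy-3,6-dimethyloxane
Product: 9 (2R)-2-ethenyl-2,5-dimethyl-3,4-dihydro-2H-pyran
Conditions: TMSOTf (1.3 equiv), iPr2NEt (1.6 equiv), CH2Cl2, −20 °C → rt
Reagents that add atoms: none
Why: In this silyl triflate/tertiary amine conversion of an acetal to an enol ether, the less hindered exocyclic methoxy oxygen is silylated and leaves, and the amine removes the only β-hydrogen (C3–H); the medium stays basic, so the ether stereocentre should keep its configuration.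

Step 7
Reactants: 10 5,7-dimethoxycoumarin
Product: 11 8-iodo-5,7-dimethoxycoumarin
Conditions: NIS (1.05 equiv), CF3CO2H (0.3 equiv), MeCN, 0 °C → rt, dark
Reagents that add atoms: N-iodosuccinimide, O=C1CCC(=O)N1I
Why: Electrophilic aromatic iodination should take C8 (ortho to 7-OMe and O1, para to 5-OMe), which is less crowded than C6 between two methoxy groups and far more nucleophilic than C3 of the pyrone; any C6 isomer would be removed by crystallisation.

Step 8
Reactants: 9 (2R)-2-ethenyl-2,5-dimethyl-3,4-dihydro-2H-pyran (1.5 equiv); 11 8-iodo-5,7-dimethoxycoumarin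
Product: 12 8-[(E)-2-[(2R)-2,5-dimethyl-3,4-dihydro-2H-pyran-2-yl]ethenyl]-5,7-dimethoxycoumarin
Conditions: Pd(OAc)2 (5 mol %), nBu4NCl (1 equiv), NaHCO3 (2.5 equiv), DMF, 70 °C
Reagents that add atoms: none
Why: In this Mizoroki–Heck reaction on the halide-bound neutral pathway, the open monosubstituted vinyl group should insert in preference to the trisubstituted enol ether, with aryl going to the terminal carbon; the neighbouring carbon is quaternary, so only benzylic β-hydrogens are available and syn elimination gives the E alkene while the base protects the enol ether.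

Step 9
Reactants: 12 8-[(E)-2-[(2R)-2,5-dimethyl-3,4-dihydro-2H-pyran-2-yl]ethenyl]-5,7-dimethoxycoumarin
Product: 13 (1S,2S)-2-(5,7-dimethoxy-2-oxochromen-8-yl)-1,4-dimethylcyclohex-3-ene-1-carbaldehyde (aryl cis to CHO)
Conditions: PhMe (0.02 M, degassed), 2,6-di-tert-butyl-4-methylpyridine (0.1 equiv), BHT (cat.), silanised sealed tube, 180 °C
Reagents that add atoms: none
Why: On heating, the allyl vinyl ether array C5=C6–O1–C2–Cα=Cβ of 12 (pyran numbering; Cβ bears the coumarin) should undergo a concerted suprafacial [3,3]-sigmatropic shift in which O1–C2 breaks and C5–Cβ forms, so that C6 becomes the formyl carbon, C5 the quaternary C1, Cβ the benzylic C6 and C2=Cα the C4=C5 alkene of 13. The closest known reaction type is the thermal Claisen ring contraction of 2-alkenyl-3,4-dihydro-2H-pyrans to cyclohex-3-ene-1-carbaldehydes. The carbocycle C5–C4–C3–C2–Cα–Cβ is closed by that one new bond across the pyran ring, and the C3H2–C4H2 bridge holds both termini so that only a boat-like, bicyclo[2.2.2]octane-shaped transition state is within reach and a chair is excluded. The quaternary centre is fixed by the (R)-ether carbon, because the styryl arm can reach C5 only from the ring face on which it stands, and the benzylic centre is fixed by the E geometry, which in the boat turns the Cβ hydrogen towards the CH2–CH2 bridge and the aryl group towards the O1–C6 side, hence aryl cis to CHO. The step needs the concerted path to win over heterolysis of the tertiary, aryl-conjugated allylic C–O bond and over retro-hetero-Diels–Alder cleavage to methacrolein and the aryl diene, either of which would cost stereochemical fidelity. A non-polar solvent, acid-free silanised glass and a hindered pyridine buffer should suppress ionisation, while the donor aryl group at Cβ and the fully substituted C2 should lower the barrier of the polarised transition state enough to stay well below cycloreversion temperatures.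

Step 10
Reactants: 13 (1S,2S)-2-(5,7-dimethoxy-2-oxochromen-8-yl)-1,4-dimethylcyclohex-3-ene-1-carbaldehyde
Product: 14 8-[(1R,6S)-6-ethynyl-3,6-dimethylcyclohex-2-en-1-yl]-5,7-dimethoxycoumarin
Conditions: MeC(O)C(N2)P(O)(OMe)2 (1.5 equiv), K2CO3 (2 equiv), MeOH/THF, 0 °C → rt
Reagents that add atoms: dimethyl (1-diazo-2-oxopropyl)phosphonate, CC(=O)C(=[N+]=[N-])P(=O)(OC)OC
Why: Seyferth–Gilbert homologation with the Ohira–Bestmann reagent suits a non-enolisable α-quaternary aldehyde; neither stereocentre carries an acidic hydrogen, and the coumarin lactone should tolerate K2CO3/MeOH at room temperature.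

Step 11
Reactants: 14 8-[(1R,6S)-6-ethynyl-3,6-dimethylcyclohex-2-en-1-yl]-5,7-dimethoxycoumarin; 11 8-iodo-5,7-dimethoxycoumarin
Product: 15 8-[2-[(1S,2R)-2-(5,7-dimethoxy-2-oxochromen-8-yl)-1,4-dimethylcyclohex-3-en-1-yl]ethynyl]-5,7-dimethoxycoumarin
Conditions: PdCl2(PPh3)2 (5 mol %), CuI (10 mol %), Et3N, DMF, 60 °C, degassed
Reagents that add atoms: none
Why: Sonogashira coupling of an aryl iodide with a terminal alkyne is reliable; the iodide offsets the electron-rich, doubly ortho-substituted arene in oxidative addition, and oxygen is excluded to prevent alkyne homocoupling.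

Step 12
Reactants: 15 8-[2-[(1S,2R)-2-(5,7-dimethoxy-2-oxochromen-8-yl)-1,4-dimethylcyclohex-3-en-1-yl]ethynyl]-5,7-dimethoxycoumarin
Product: 16 8-[(Z)-2-[(1R,2R)-2-(5,7-dimethoxy-2-oxochromen-8-yl)-1,4-dimethylcyclohex-3-en-1-yl]ethenyl]-5,7-dimethoxycoumarin (target)
Conditions: H2 (1 atm), Pd/CaCO3 poisoned with Pb(OAc)2 (Lindlar catalyst), quinoline, EtOAc, rt, dark
Reagents that add atoms: none
Why: Lindlar semi-hydrogenation delivers both hydrogens to one face of the alkyne and so gives the Z alkene; the poisoned catalyst should leave the trisubstituted ring alkene and the two coumarin C3=C4 bonds alone.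

## Compound list

1 | (R)-(−)-linalool, (3R)-3,7-dimethylocta-1,6-dien-3-ol | C=C[C@](C)(O)CCC=C(C)C | starting material
2 | (3R)-5-(5,5-dimethyl-1,2,4-trioxolan-3-yl)-3-methylpent-1-en-3-ol (secondary ozonide) | C=C[C@](C)(O)CCC1OOC(C)(C)O1 | intermediate
3 | (4R)-4-hydroxy-4-methylhex-5-enal | C=C[C@](C)(O)CCC=O | intermediate
4 | (5R)-5-ethenyl-5-methyloxolan-2-ol (both anomers) | C=C[C@@]1(C)CCC(O)O1 | intermediate
5 | (3R)-3-methylhept-1-ene-3,6-diol (both C6 epimers) | C=C[C@](C)(O)CCC(C)O | intermediate
6 | (5R)-5-hydroxy-5-methylhept-6-en-2-one | C=C[C@](C)(O)CCC(C)=O | intermediate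
7 | (3R)-7-methoxy-3,6-dimethylhepta-1,6-dien-3-ol (E/Z mixture) | C=C[C@](C)(O)CCC(C)=COC | intermediate
8 | (6R)-6-ethenyl-2-methoxy-3,6-dimethyloxane (mixture at C2, C3) | COC1O[C@@](C)(C=C)CCC1C | intermediate
9 | (2R)-2-ethenyl-2,5-dimethyl-3,4-dihydro-2H-pyran | CC1=CO[C@@](C)(C=C)CC1 | intermediate
10 | 5,7-dimethoxycoumarin | COc1cc(OC)c2ccc(=O)oc2c1 | starting material
11 | 8-iodo-5,7-dimethoxycoumarin | COc1cc(OC)c2ccc(=O)oc2c1I | intermediate
12 | 8-[(E)-2-[(2R)-2,5-dimethyl-3,4-dihydro-2H-pyran-2-yl]ethenyl]-5,7-dimethoxycoumarin | CC1=CO[C@@](C)(/C=C/c2c(OC)cc(OC)c3ccc(=O)oc23)CC1 | intermediate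
13 | (1S,2S)-2-(5,7-dimethoxy-2-oxochromen-8-yl)-1,4-dimethylcyclohex-3-ene-1-carbaldehyde (aryl cis to CHO) | O=C[C@@]1(C)CCC(C)=C[C@H]1c1c(OC)cc(OC)c2ccc(=O)oc12 | intermediate
14 | 8-[(1R,6S)-6-ethynyl-3,6-dimethylcyclohex-2-en-1-yl]-5,7-dimethoxycoumarin (aryl cis to ethynyl) | C#C[C@@]1(C)CCC(C)=C[C@H]1c1c(OC)cc(OC)c2ccc(=O)oc12 | intermediate
15 | 8-[2-[(1S,2R)-2-(5,7-dimethoxy-2-oxochromen-8-yl)-1,4-dimethylcyclohex-3-en-1-yl]ethynyl]-5,7-dimethoxycoumarin | COc1cc(OC)c2ccc(=O)oc2c1C#C[C@@]1(C)CCC(C)=C[C@H]1c1c(OC)cc(OC)c2ccc(=O)oc12 | intermediate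
16 | 8-[(Z)-2-[(1R,2R)-2-(5,7-dimethoxy-2-oxochromen-8-yl)-1,4-dimethylcyclohex-3-en-1-yl]ethenyl]-5,7-dimethoxycoumarin | COc1cc(OC)c2ccc(=O)oc2c1/C=C\[C@@]1(C)CCC(C)=C[C@H]1c1c(OC)cc(OC)c2ccc(=O)oc12 | target

## Step count and risks

Total step count: 12. Longest linear sequence: 11 (steps 1–6 and 8–12, from linalool). Step 7 supplies iodide 11, which is used in steps 8 and 11.

**Steps most likely to fail**

**Step 9.**
- **What may go wrong:** The tertiary allylic C–O bond, now conjugated with a very electron-rich arene, may ionise. Fragmentation and recombination through retro-hetero-Diels–Alder cleavage may also set in before the strained boat transition state is reached. Either process would bring loss of stereochemical fidelity or elimination.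
- **Fallback:** It sets out from 11 and comes back at 13.
- **Diene synthesis:** Mizoroki–Heck coupling of 11 with 2-methylbut-3-en-2-ol (Pd(OAc)2, nBu4NCl, NaHCO3, DMF, 80 °C) should give (E)-8-(3-hydroxy-3-methylbut-1-enyl)-5,7-dimethoxycoumarin F1. Mild acid dehydration (PPTS cat., PhMe, 80 °C, molecular sieves) should give (E)-8-(3-methylbuta-1,3-dienyl)-5,7-dimethoxycoumarin F2.
- **Cycloaddition:** A catalytic enantioselective Diels–Alder reaction of F2 with methacrolein follows, run in CH2Cl2 at low temperature. The catalyst is a Tf2NH-activated B-(o-tolyl)oxazaborolidine derived from diphenylprolinol.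
- **Outcome:** The reaction forms C1–C6 and C2–C3 with "ortho" regiochemistry. The endo orientation of the formyl group places CHO cis to the aryl group, and the catalyst enantiomer is chosen to deliver 13.

**Step 8.**
- **What may go wrong:** The σ-alkylpalladium intermediate carries the enolate-like ring oxygen in the β position. β-Oxygen elimination with ring opening may therefore compete with β-hydride elimination, as may arylation at the enol ether. The doubly ortho-substituted iodide also inserts slowly.
- **Fallback:** It sets out from 8 and 11 and comes back at 12. The order of events is reversed so that no enol ether is present during the palladium step.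
- **Sequence:** Heck coupling of acetal 8 with 11 under the same conditions should give 8-[(E)-2-[(2R)-6-methoxy-2,5-dimethyloxan-2-yl]ethenyl]-5,7-dimethoxycoumarin F3. Here the β-oxygen is only a poor alkoxide-type leaving group. Methanol is then removed with TMSOTf and excess iPr2NEt in CH2Cl2 at −78 → −20 °C to give 12. Amine buffering and low temperature are needed because the ether C–O bond is more labile at this stage.

**Step 12.**
- **What may go wrong:** The alkyne is shielded by a quaternary carbon on one side and a 2,6-disubstituted arene on the other. Hydrogen uptake may stall, or forcing conditions may bring over-reduction, Z to E isomerisation or attack on the coumarin C3=C4 bonds.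
- **Fallback:** It sets out from 13 and 11 and comes back at 16, bypassing steps 10–12.
- **Sequence:** Stork–Zhao olefination of 13 (Ph3P+CH2I I−, NaN(SiMe3)2, THF/DMPU, −78 °C) should give 8-[(1R,6S)-6-[(Z)-2-iodoethenyl]-3,6-dimethylcyclohex-2-en-1-yl]-5,7-dimethoxycoumarin F4. Miyaura borylation of 11 (B2pin2, Pd(dppf)Cl2, KOAc, dioxane, 80 °C) should give 5,7-dimethoxy-8-(4,4,5,5-tetramethyl-1,3,2-dioxaborolan-2-yl)coumarin F5. Suzuki–Miyaura coupling of F4 with F5 (Pd(dppf)Cl2, K3PO4, THF/H2O, 50 °C) proceeds with retention of alkene geometry and should give 16.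

## Further compounds

F1 | step 9 | (E)-8-(3-hydroxy-3-methylbut-1-enyl)-5,7-dimethoxycoumarin | CC(C)(O)/C=C/c1c(OC)cc(OC)c2ccc(=O)oc12
F2 | step 9 | (E)-8-(3-methylbuta-1,3-dienyl)-5,7-dimethoxycoumarin | CC(=C)/C=C/c1c(OC)cc(OC)c2ccc(=O)oc12
F3 | step 8 | 8-[(E)-2-[(2R)-6-methoxy-2,5-dimethyloxan-2-yl]ethenyl]-5,7-dimethoxycoumarin (mixture at the acetal and adjacent carbon) | COC1O[C@@](C)(/C=C/c2c(OC)cc(OC)c3ccc(=O)oc23)CCC1C
F4 | step 12 | 8-[(1R,6S)-6-[(Z)-2-iodoethenyl]-3,6-dimethylcyclohex-2-en-1-yl]-5,7-dimethoxycoumarin | I/C=C\[C@@]1(C)CCC(C)=C[C@H]1c1c(OC)cc(OC)c2ccc(=O)oc12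
F5 | step 12 | 5,7-dimethoxy-8-(4,4,5,5-tetramethyl-1,3,2-dioxaborolan-2-yl)coumarin | COc1cc(OC)c2ccc(=O)oc2c1B1OC(C)(C)C(C)(C)O1
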